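The runs are simulated for substances that don't exist, and the scatter is random.

Late in the dusk run the target readings stop rising, at 0.0127 M and then 0.0126 M, a share of 42.0% of the charge. Yet 58.0% of the charge is not there as target, more than is. We therefore read the flat stretch as a balance between two rates, not as an end: target is made and target is lost.

| flask | starting material | reagent | time |
|---|---|---|---|
| dawn | 0.0500 M | 0.150 M |  |
| dusk | 0.0300 M | 0.130 M |  |
| noon | 0.0500 M | 0.300 M |  |
| autumn | 0.150 M | 0.150 M |  |
| midnight | 0.0500 M | 0.150 M | 26 min |

- dawn run (time / min: [target] / M): 0.24: 0.0010; 0.72: 0.0026; 1.4: 0.0047; 2.2: 0.0073; 3.1: 0.0125; 4.2: 0.0181; 5.3: 0.0199; 6.6: 0.0216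
- dusk run (time / min: [target] / M): 0.24: 0; 0.72: 0.0010; 1.4: 0.0030; 2.2: 0.0062; 3.1: 0.0079; 4.2: 0.0115; 5.3: 0.0127; 6.6: 0.0126
- noon run (time / min: [target] / M): 0.24: 7 × 10⁻⁴; 0.72: 0.0019; 1.4: 0.0040; 2.2: 0.0104; 3.1: 0.0160; 4.2: 0.0179; 5.3: 0.0227; 6.6: 0.0225
- autumn run (time / min: [target] / M): 0.24: 0.0010; 0.72: 0.0039; 1.4: 0.0109; 2.2: 0.0221; 3.1: 0.0326; 4.2: 0.0433; 5.3: 0.0490; 6.6: 0.0531

(standard deviation of a reading: 8 × 10⁻⁴ M)

- Overall: starting material + reagent -> target.
- Constant volume, constant temperature.
- The analysis sees a species whether free or bound.
- "The second partner" is reagent.
- An order is taken over about fifteen percent of the charge, up and down.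

1. the exponent of [reagent] in the starting rate at the charge of the dawn run (at the point where two percent of the starting material have become target)
2. the exponent of [starting material] in the starting rate at the charge of the dawn run (at the point where two percent of the starting material have become target) (one fixed amount of target, the same in the runs compared)
3. target in the midnight run at 26 min, as a share of the starting material charged

Our own reckoning uses two times. The fill time is the charge divided by the mean rise between 0.72 min and 4.2 min, and we take it from the dawn run, whose charge midnight repeats. The loss time is the target share divided by the share lost per minute, assuming that loss goes with the target present. We count the whole share not present as target as unused, as an assumption; making is then the unused share over the fill time, and loss is the target share over the loss time. Where they balance, their ratio has no time in it: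

fill time = 11.2 min

loss time / fill time = target share / unused share = 0.724

loss time = 8.13 min

We carry this ratio from dusk to dawn as an assumption. The last dawn reading, at 6.6 min, is a share of 43.2%. Running both processes on for 19.4 min, and counting all the rest as unused, which is generous, gives a rough estimate for midnight:

16.7%

So expect a fall after the top, not a plateau.

The forecast differs: order 0 in reagent, 0.5 in starting material, and 45% at midnight, saying “so at 26 min I expect the plateau”.

The flask gives 10.5% at midnight, below both estimates, with order 0.20 in reagent and 0.57 in starting material. A fit with the main steps alone gave 91.5% for midnight.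

    starting material + reagent → intermediate (6.060 /M/min)
    intermediate → target (0.8160 /min)
    starting material + reagent ⇌ idle substrate-reagent adduct, settled at all times (21.70 /M)
    target → decomposed product (0.1248 /min)

The autumn readings were still climbing at 6.6 min, at a share of 35.4%. Taking the loss time of 8.13 min to hold in the autumn run too, we reckon a loss of 0.0435 /min of its charge at that reading, against a net gain of 0.0210 /min between 5.3 min and 6.6 min, which puts making at about 1.48 times loss.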